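In a one-step world, solid substrate + partner → target, the birch run would end at 71.4 % of its solid substrate, with partner as the limiting reagent. At 10.0 d it reads 33.1 %.

| flask | solid substrate | partner | remark | time |
|---|---|---|---|---|
| birch | 0.028 M | 0.020 M | run made earlier |  |
| maple | 0.044 M | 0.020 M | run made earlier |  |
| flask | 0.020 M | 0.0200 M |  | 10 d |

| run | time / d | target / % |
|---|---|---|
| birch | 1.25 | 16.3 |
| birch | 4.00 | 31.4 |
| birch | 6.00 | 32.6 |
| birch | 10.0 | 33.1 |
| maple | 0.833 | 6.9 |
| maple | 1.67 | 14.3 |
| maple | 4.00 | 20.0 |
| maple | 10.0 | 21.7 |

(readings scatter by 0.5 percentage points)

- solid, in amounts per volume of the solution: solid substrate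
- the numbers in the tables scatter by 0.5 percentage points (one standard deviation)
- at the start none of the solid substrate is in solution

- beta: doubling the dissolution coefficient of the solid substrate, all else as stated
- alpha: doubling the solubility of the solid substrate, all else as stated
- epsilon: doubling the amount of partner, all else as stated

Counted in molarity, the last readings stand at 0.00927 M of target in birch and 0.00955 M in maple, although maple holds more solid. Both runs hold the same partner charge, so the reckoning here freezes the partner yield f, the target standing at the end per partner charged, read as 47.0 %.

For the next person at the bench: the flask holds 0.020 M of solid substrate, none of it dissolved at the start, and 0.0200 M of partner. Its solid charge exceeds what f calls for, so at 10 d the target should stand at f times partner charge over solid charge, 47.0 %. Birch rose by 0.5 percentage points from 6.00 d to 10.0 d, against a scatter of 0.5 points in one reading, so this reckoning counts on no gain from waiting. The partner charge is not to be cut: in this reckoning the target is f times that charge, although birch and maple hold the same partner charge and do not test this.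

- the target standing at 10 d, as a percentage of the solid substrate charged
- the change that raises the amount of target at 10 d, in percent of the solid substrate charged most ("none" if none brings more than 2 percentage points) (beta / alpha / epsilon / none)
- amount of target at 10 d, in percent of the solid substrate charged, after beta

The forecast gives 47 % (range 45 % to 49.5 %), epsilon as the best change, and 58 % after beta (range 47 % to 65 %), reading the plateau as “partner being lost in parallel”.

The flask gives 45.5 %, with epsilon as the best change and 51.2 % after beta, which is 6.8 points below the forecast. At 10.0 d the decomposed reagent stands at 0.0109 M and the partner at 0.030 % of its charge, while the decomposed reagent and the target's 0.00910 M together make 0.0200 M, the partner charge to the digits shown. The partner yield of this flask is 45.5 %, against the 47.0 % read from birch and maple.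

    solid substrate ⇌ dissolved substrate, rate k1*(cs1 - [dissolved substrate]) while solid is left; crystals form when [dissolved substrate] > cs1 (solubility = 11.0 mM, k = 0.00100 min⁻¹)
    dissolved substrate + partner → target (k = 0.0500 M⁻¹ min⁻¹)
    2 dissolved substrate → side product (k = 0.00880 M⁻¹ min⁻¹)
    partner → decomposed reagent (k = 3.00 × 10⁻⁴ min⁻¹)

On the neighbour flask with 0.0080 M of partner, f gives 18.8 % of the solid substrate charged. The computed neighbour flask shows 19.4 %.

(The numbers in the tables are simulated for substances that don't exist; scatter was added.)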